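(Readings and results are simulated with constants of no real substance, and the scatter is random.)

We have no rate constants for these flasks, so we read one rate from the runs and keep a ledger of the gas.

| setting | south | west | south-east | alpha | gamma | delta | zeta | eta |
|---|---|---|---|---|---|---|---|---|
| substrate | 1.8 mM | 6.9 mM | 10 mM | 2.5 mM | 6.0 mM | 3.0 mM | 5.0 mM | 10 mM |
| partner | 9 mM | 9 mM | 5.3 mM | 2.50 mM | 20.0 mM | 5.00 mM | 2.50 mM | 9.00 mM |
| gas | 2.2 mM (held) | 2.2 mM (held) | 2.2 mM (held) | 2.2 mM (held) | 2.2 mM (held) | 2.2 mM (held) | 2.2 mM (held) | 2.2 mM (held) |
| remark | run made earlier | run made earlier | run made earlier |  |  |  |  |  |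
| time |  |  |  | 2.0 min | 2.0 min | 2.0 min | 2.0 min | 2.0 min |

| run | time / s | open intermediate / % | product / % |
|---|---|---|---|
| south | 10.0 | 7.8 | 2.3 |
| south | 12.0 | 7.9 | 0 |
| south | 25.0 | 22.3 | 0 |
| south | 40.0 | 35.2 | 0 |
| south | 50.0 | 42.5 | 1.9 |
| south | 60.0 | 54.0 | 0.6 |
| south | 80.0 | 67.1 | 0 |
| west | 10.0 | 3.4 | 0 |
| west | 12.0 | 2.5 | 0 |
| west | 25.0 | 7.4 | 0 |
| west | 40.0 | 12.1 | 0 |
| west | 50.0 | 15.3 | 0.7 |
| west | 60.0 | 19.3 | 2.6 |
| west | 80.0 | 24.0 | 0 |
| south-east | 15.0 | 5.0 | 0 |
| south-east | 30.0 | 6.9 | 0.8 |
| south-east | 50.0 | 13.0 | 0 |
| south-east | 60.0 | 15.2 | 0 |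
| south-east | 80.0 | 17.7 | 0.2 |

(scatter of a reading: 1 percentage point)

- what was read earlier has a scatter of 1 percentage point, one standard deviation
- at the start none of the gas is in solution

1. the flasks by amount of open intermediate, in percent of the substrate charged, highest first, at 2.0 min (alpha / gamma / delta / zeta / eta)
2. the same order at 8.0 min (alpha / gamma / delta / zeta / eta)
3. the amount of open intermediate, in percent of the substrate charged of the flask you put first, at 2.0 min
4. the amount of open intermediate, in percent of the substrate charged of the flask you put last, at 2.0 min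

None of the gas is in solution at the start, and we suppose that each mole of it enters at a steady pace and then has to be booked somewhere. In the south-east run, 17.7% of 10 mM of substrate has opened by 80.0 s, which reads 0.0221 mM s⁻¹. We call this the supply rate, the gas per second that reaches plentiful substrate. The reading carries a scatter of 1 percentage point.

The west run reads 0.0207 mM s⁻¹, close to that, so between these two runs, which differ in partner too, the pace does not follow the substrate charge. We read that as gas entry being the rate-limiting step. The south run, with its small charge, reads 0.0151 mM s⁻¹, which is slower.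

Now the ledger. The credit by 2.0 min is 2.65 mM of gas. In eta, [substrate] starts at 10 mM, so the debit is that credit, 26.5% of the charge, and 7.35 mM of substrate stays. The same credit gives 44.2% in gamma, 53.1% in zeta and 88.5% in delta.

In alpha it comes to 106%, so there the books close on the charge and not on the supply. The closing is slow: the south run was credited 98.3% at its last reading and showed 67.1%. We therefore put alpha above that reading and below its charge. Our order runs alpha, delta, zeta, gamma, eta. By 8.0 min the credit of 10.6 mM passes the largest charge, so the ledger ranks nothing there and we give no order.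

The forecast reasons that “the smallest charges lead in per cent”. It gives alpha > delta > zeta > gamma > eta at 2.0 min and zeta > alpha > delta > eta > gamma at 8.0 min, with 72% first and 27% last.

    substrate + reagent → open intermediate (k = 110 L mol⁻¹ s⁻¹)
    reagent + partner → second intermediate (k = 3.80 L mol⁻¹ s⁻¹)
    open intermediate + second intermediate → product (k = 0.770 L mol⁻¹ s⁻¹)
    reagent ⇌ dormant form (K = 9.20, k = 0.00830 s⁻¹)
    gas ⇌ reagent, rate k5*(csat - [reagent]) (kL = 0.0110 s⁻¹)

The flasks give alpha > delta > zeta > gamma > eta at 2.0 min and eta > zeta > alpha > gamma > delta at 8.0 min. The gas feeds the reagent, so the supply rate is the pace of reagent reaching substrate. Eta holds 27.2% against its credit of 26.5%, and open intermediate has taken nearly all of the reagent booked there. The neighbour of eta with 6.0 mM of substrate is credited 44.2% and holds 42.8%. Alpha holds 84.8%, which is 13 points above the forecast. That figure is owed to reading alpha at 2.00 min and not later: alpha stands at 84.8% then and at 40.3% at 20.0 min, a change of −45 points.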